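## The problem

The target 35 is a (3R)-isoflavan: a chroman (rings A and C) that carries at C3 an aryl ring B, and ring B is fused through O2′ and C3′ to a 2,2-dimethyl-2H-pyran (ring D). The B/D unit is therefore a 5-hydroxy-2,2-dimethyl-2H-chromen-8-yl group. C3 is the only stereocentre. It is a benzylic CH between two methylene groups, nothing else in the molecule can direct it, and so a catalyst or reagent has to set it. Once it stands β to every carbonyl group of the route it cannot epimerise. Ring A is pentasubstituted (C4a alkyl, C5 OMe, C6 H, C7 OH, C8 CHO, C8a O1). Formylation of a preformed 5,7-dioxygenated chroman cannot tell C8 from C6, and the oxygens at C5 and C7 must be told apart as OMe and OH. The fragile parts are the styrene-type C3″=C4″ olefin of ring D (no hydrogenation, no strong acid, no electrophilic oxidant, photochromic under short-wave UV), the ortho-hydroxy aldehyde and the electron-rich phenols. The enabling feature is that oxygen-bearing carbons (C5, C7, C8a) alternate with carbon- or hydrogen-bearing ones (C4a, C6, C8) around ring A. This is the pattern that a vinylketene (C8a, C6, C5, C4a) and an ynol ether (C7, C8) deliver in a benzannulation. In that construction the hydroxyl appears free at C8a, next to the C4a side chain and ready for the O1–C2 closure, while C7–O arrives silylated and C5–O methylated.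

## Retrosynthesis

**Ring C, O1–C2.** Target 35 is traced through its B-ring MOM ether 34 to the open triol aldehyde 33 by cutting O1–C2. The neighbouring cut C4–C4a would ask for a Friedel–Crafts closure with ring-A regiocontrol; the chosen cut is an SN2 displacement at a primary carbon that cannot touch C3. The forward reaction needs a primary alcohol and a free C8a hydroxyl. The C7 hydroxyl of 33 cannot reach the chain, so it needs no protection.

**Unmasking.** 33 comes from phenol 31, in which C7–O is a silyl ether, the chain oxygen a silyl ether and the C8 formyl group a diethyl acetal. One fluoride treatment followed by a weakly acidic aqueous phase should remove all three masks, via the acetal triol 32. 31 is no simpler in skeleton, but it is the direct product of the ring-forming step.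

**Ring A, C8–C8a, C6–C7 and C4a–C8a.** 31 is cut into cyclobutenone 22 and siloxyalkyne 26. Against late formylation or a cross-coupling on a preformed arene, this cut places all five substituents by bond construction. Ring A disappears and leaves a four-membered ring carrying the chiral chain and a three-carbon alkyne. The forward reaction must be regiospecific in the ketene–ynol ether [2+2] and must tolerate the chromene, the acetal and two silyl ethers at about 100 °C.

**Siloxyalkyne, C7–O.** 26 is cut at the alkyne C–O bond back to 3,3-diethoxyprop-1-yne 23, through acetylide 24 and ynolate 25. The forward reaction is oxidation of the acetylide to the ynolate and O-silylation with a bulky silyl group.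

**Cyclobutenone, C4a–C5 and C6–C8a.** 22 is the [2+2] adduct of the aldoketene 21 and methoxyethyne 20 (from chloroacetal 18). This cut is preferred to alkylation of a preformed cyclobutenone, which has no usable enolate. Ketene 21 is traced to diazoketone 17 and this to acid 15; the diazo carbon becomes C4a and the carboxyl carbon C8a. The forward reaction is a Wolff rearrangement in the presence of the ynol ether.

**Stereocentre, C3–C1′.** Acid 15 is the opened and silylated form of lactone 12, which is cut at the aryl–C3 bond into boronic acid 10 and furan-2(5H)-one 11. The alternative, an asymmetric hydrogenation at C3, is excluded by the chromene olefin. The cut gives an achiral aryl donor and a commercial acceptor, and asks for a catalytic enantioselective 1,4-addition.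

**Ring D, O2′–C2″ and C3′–C4″.** 10 comes from bromochromene 7, and 7 from propargyl ether 5 by an aromatic propargyl Claisen rearrangement. 5 is assembled from 4-bromoresorcinol 1 through mono-MOM ether 3 and the propargylic chloride 4. Bromine later becomes the C1′ handle and meanwhile blocks one ortho position, so the rearrangement can only go to the carbon between the two oxygens. The MOM ether leaves only one oxygen free for the pyran closure.

## Roads not taken

**Alternative 1:** The pyran ring would be cut at C3–C4 and O1–C2, giving lactol A1. In the forward step, base eliminates sulfone A2 to an A-ring quinone methide, and a chiral secondary-amine catalyst turns arylacetaldehyde A3 into an enamine; their [4+2] union closes ring C and sets C3 in one catalytic operation.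
- Merits: convergence and brevity. The isoflavan core is reached in fewer steps than in the chosen plan, and the stereocentre is made in the ring-forming step. In both respects this road is better.
- Weak points: A1 carries a symmetric 5,7-dimethoxy ring with hydrogen at C8. The 7-OMe would then have to be cleaved beside the 5-OMe, and C8 formylated beside the electronically similar C6. C3 in A1 lies next to the lactol carbon and can epimerise through the ring-opened aldehyde before the lactol is reduced. A3 is an electron-rich arylacetaldehyde prone to self-condensation. Ionic deoxygenation of the lactol uses acid that the chromene does not tolerate.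
- Set against it: the chosen plan fixes every A-ring position by construction and sets C3 where it is not enolisable.

**Alternative 2:** C2–C3 and C3–C4 would be cut so that C3 with ring B is inserted as one carbon into benzofuran A5. The chlorocarbene from diazirine A6 adds to the furan double bond and the cyclopropane opens with loss of chloride to isoflavylium salt A4.
- Merits: the shortest assembly of the skeleton, from a cheap heteroarene.
- Weak points: A4 is achiral and fully oxidised, so C3 must be set afterwards by asymmetric reduction. That reduction has to precede ring D, which must then be built late on ring B after differential deprotection. Ring A is again 5,7-dimethoxy without the formyl group, and chlorodiazirines of electron-rich arenes are of limited stability.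
- Comparison: this road reaches the skeleton faster, but leaves three selectivity problems open (configuration at C3, C7 against C5 oxygen, C8 against C6 carbon). The chosen plan settles them in the design, at the price of a longer linear sequence.

**Alternative 3:** O2′–C2″ and C3′–C4″ would be cut last. Propargyl ether A8 of the complete isoflavan rearranges thermally to A7, the 4′-O-silyl ether of the target.
- Merits: the chromene olefin is made at the very end, so no earlier step has to respect it. Here this road is better than the chosen plan, in which ring D must survive an organolithium, rhodium catalysis, irradiation, heating and a final acid treatment. The rearrangement is also regiochemically forced, because C1′ is substituted.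
- Weak points: it is an endgame only. A8 already contains the pentasubstituted ring A and the C3 stereocentre, which must come from elsewhere. Selective propargylation of the 2′-hydroxyl beside the 7-hydroxyl costs protecting-group steps, and a free salicylaldehyde with a terminal alkyne must be heated to 150–180 °C.
- Comparison: the chosen plan uses the same Claisen logic at the start, on a simple bromide where bromine blocks the other ortho position, and combines it with a construction of ring A. Chromene tolerance has been checked for every later step.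

Key step: step 11

## Route

Remarks on the chemistry:
- Ar in the step names stands for 5-(methoxymethoxy)-2,2-dimethyl-2H-chromen-8-yl.
- Cyclobutenone 22 is formed and used as a mixture of epimers at its ring carbon C4, which becomes aromatic C4a.
- The (R)-ligand in step 5 is chosen by analogy with the facial selectivity established for cyclic enones and unsaturated lactones. The absolute configuration of 12 is to be confirmed at that stage, and the other ligand enantiomer used if needed.

Step 1
Reactants: 1 4-bromobenzene-1,3-diol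
Product: 3 2-bromo-5-(methoxymethoxy)phenol, via disodium 4-bromobenzene-1,3-diolate 2 (not isolated)
Conditions: NaH (2.1 equiv), DMF, 0 °C; MOMCl (1.0 equiv), −20 → 0 °C; aq. NH4Cl
Reagents that add atoms: chloromethyl methyl ether, COCCl
Why: Williamson-type MOM ether formation on the dianion: with both hydroxyls deprotonated, one equivalent of electrophile should go to the more basic and less hindered oxygen para to bromine, since the oxygen ortho to bromine is inductively deactivated and shielded.

Step 2
Reactants: 3 2-bromo-5-(methoxymethoxy)phenol; 4 3-chloro-3-methylbut-1-yne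
Product: 5 1-bromo-4-(methoxymethoxy)-2-[(2-methylbut-3-yn-2-yl)oxy]benzene
Conditions: 4 (1.5 equiv), CuCl2·2H2O (1 mol %), DBU, MeCN, 0 °C
Reagents that add atoms: none
Why: Copper-catalysed O-propargylation of a phenol with a tertiary propargylic chloride under amidine base, the standard entry to aryl 1,1-dimethylpropargyl ethers; aryl bromide and MOM ether are inert at 0 °C.

Step 3
Reactants: 5 1-bromo-4-(methoxymethoxy)-2-[(2-methylbut-3-yn-2-yl)oxy]benzene
Product: 7 8-bromo-5-(methoxymethoxy)-2,2-dimethyl-2H-chromene, via allenylphenol 6 (not isolated)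
Conditions: PhNEt2, 170 °C
Reagents that add atoms: none
Why: Aromatic propargyl Claisen rearrangement: the [3,3] shift can only deliver to the carbon between the two oxygens because the other ortho position carries bromine; allenylphenol 6 then undergoes 1,5-hydrogen shift and oxa-6π closure on the only free oxygen.

Step 4
Reactants: 7 8-bromo-5-(methoxymethoxy)-2,2-dimethyl-2H-chromene
Product: 10 [5-(methoxymethoxy)-2,2-dimethyl-2H-chromen-8-yl]boronic acid, via aryllithium 8 (not isolated), via lithium triisopropoxyborate 9 (not isolated)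
Conditions: n-BuLi, THF, −78 °C; B(OiPr)3, −78 °C → rt; dil. aq. HCl to pH 5, 0 °C
Reagents that add atoms: triisopropyl borate, CC(C)OB(OC(C)C)OC(C)C; water, O
Why: Bromine–lithium exchange at −78 °C is much faster than ortho-lithiation next to the MOM ether; borate trapping and mild hydrolysis are the standard route to arylboronic acids, and the brief weakly acidic work-up spares the MOM group.

Step 5
Reactants: 10 [5-(methoxymethoxy)-2,2-dimethyl-2H-chromen-8-yl]boronic acid; 11 furan-2(5H)-one
Product: 12 (4R)-4-Ar-oxolan-2-one
Conditions: [Rh(OH)((R)-binap)]2 (3 mol % Rh), 11 (2 equiv), dioxane–H2O (10:1), 40 °C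
Reagents that add atoms: none
Why: Hayashi–Miyaura asymmetric 1,4-addition to an unsaturated lactone: the aryl–rhodium/(R)-BINAP complex selects one enantioface of the butenolide in the insertion step and water protonates the rhodium enolate, so C3 of the target is set here by the ligand; base-free conditions at 40 °C limit protodeboronation.

Step 6
Reactants: 12 (4R)-4-Ar-oxolan-2-one
Product: 15 (3R)-3-Ar-4-[(tert-butyldimethylsilyl)oxy]butanoic acid, via lithium hydroxybutanoate 13 (not isolated), via bis-silyl derivative 14 (not isolated)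
Conditions: LiOH·H2O, THF–H2O, 0 °C → rt, evaporate; TBSCl, imidazole, DMF, rt; K2CO3, MeOH–THF–H2O, rt; aq. KHSO4 to pH 4
Reagents that add atoms: lithium hydroxide, [Li+].[OH-]; tert-butyldimethylsilyl chloride, CC(C)(C)[Si](C)(C)Cl
Why: Saponification, exhaustive silylation and selective solvolysis of the labile silyl ester is the standard way to open a γ-lactone to a silyloxy acid without relactonisation; the stereocentre is β to the carboxyl group and cannot enolise.

Step 7
Reactants: 15 (3R)-3-Ar-4-[(tert-butyldimethylsilyl)oxy]butanoic acid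
Product: 17 (4R)-4-Ar-5-[(tert-butyldimethylsilyl)oxy]-1-diazopentan-2-one, via isobutyl carbonic anhydride 16 (not isolated)
Conditions: i-BuOCOCl, Et3N, THF, −15 °C; TMSCHN2, MeCN, 0 °C → rt
Reagents that add atoms: (trimethylsilyl)diazomethane, C[Si](C)(C)C=[N+]=[N-]
Why: First half of an Arndt–Eistert homologation: acylation of the diazoalkane by a mixed carbonic anhydride, with loss of the silyl group on work-up, avoids an acid chloride and its hydrogen chloride, so MOM and TBS ethers are not at risk.

Step 8
Reactants: 18 2-chloro-1,1-dimethoxyethane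
Product: 20 methoxyethyne, via sodium methoxyethynide 19 (not isolated)
Conditions: NaNH2 (3.3 equiv), liq. NH3, −33 °C; aq. NaCl, −70 °C → rt; distil into cold CH2Cl2
Reagents that add atoms: none
Why: Twofold base-induced elimination (methanol, then hydrogen chloride) from a chloroacetal, the classical preparation of alkoxyacetylenes; the acetylide is protonated on quenching and the volatile alkyne is collected as a cold solution.

Step 9
Reactants: 17 (4R)-4-Ar-5-[(tert-butyldimethylsilyl)oxy]-1-diazopentan-2-one; 20 methoxyethyne
Product: 22 4-[(2R)-2-Ar-3-[(tert-butyldimethylsilyl)oxy]propyl]-3-methoxycyclobut-2-en-1-one (both C4 epimers), via ketene 21 (not isolated)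
Conditions: hν (365 nm LED), 20 (5 equiv), CH2Cl2, 0 °C
Reagents that add atoms: none
Why: Photochemical Wolff rearrangement gives aldoketene 21 at low stationary concentration, and its [2+2] cycloaddition with the excess ynol ether (alkyne CH carbon to ketene carbonyl carbon) gives the 3-alkoxy-4-alkylcyclobutenone; the wavelength is chosen to lie beyond the chromene absorption, and the new ring stereocentre is uncontrolled and irrelevant.

Step 10
Reactants: 23 3,3-diethoxyprop-1-yne
Product: 26 [(3,3-diethoxyprop-1-yn-1-yl)oxy]tri(propan-2-yl)silane, via lithium acetylide 24 (not isolated), via lithium ynolate 25 (not isolated)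
Conditions: LiHMDS, THF, −78 °C; t-BuOOLi (from t-BuOOH and LiHMDS), −78 → 0 °C; TIPSOTf, −78 °C; Et3N-deactivated silica
Reagents that add atoms: tert-butyl hydroperoxide, CC(C)(C)OO; triisopropylsilyl trifluoromethanesulfonate, CC(C)[Si](C(C)C)(C(C)C)OS(=O)(=O)C(F)(F)F
Why: Electrophilic oxygenation of a lithium acetylide by a lithium alkyl peroxide gives the ynolate, and a bulky silyl triflate silylates it on oxygen, a known route to functionalised siloxyalkynes; the propargylic acetal is a spectator under these basic conditions.

Step 11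
Reactants: 22 4-[(2R)-2-Ar-3-[(tert-butyldimethylsilyl)oxy]propyl]-3-methoxycyclobut-2-en-1-one; 26 [(3,3-diethoxyprop-1-yn-1-yl)oxy]tri(propan-2-yl)silane
Product: 31 6-[(2R)-2-Ar-3-[(tert-butyldimethylsilyl)oxy]propyl]-2-(diethoxymethyl)-5-methoxy-3-[tri(propan-2-yl)silyloxy]phenol, via vinylketene 27 (not isolated), via vinylcyclobutenone 28 (not isolated), via dienylketene 29 (not isolated), via cyclohexadienone 30 (not isolated)
Conditions: 26 (1.5 equiv), toluene, 80 → 110 °C (sealed, base-washed glass)
Reagents that add atoms: none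
Why: Danheiser benzannulation in its cyclobutenone–siloxyalkyne form, a known route to resorcinol monosilyl ethers. Thermal conrotatory 4π opening of 22, with the ring-C4 alkyl group rotating outward, gives vinylketene 27, whose electrophilic ketene carbon is attacked by the acetal-bearing carbon of ynol ether 26 in a regiospecific [2+2] to 28 (bonds C8–C8a and C6–C7). 28 reopens to dienylketene 29, and ring A closes by thermal disrotatory 6π electrocyclisation between the ketene carbon and the chain-bearing terminus (bond C4a–C8a) to dienone 30, which tautomerises to phenol 31. No stereocentre is created: the ring stereocentre of 22 becomes aromatic C4a, and the remote benzylic centre has no acidic hydrogen and is not touched. The selectivity needed is the regiochemistry of the ketene–alkyne [2+2], and the matched polarisation of ketene carbonyl carbon and the alkyne carbon β to oxygen secures it, putting OH at C8a, the acetal at C8 and the silyloxy group at C7. Neutral aprotic conditions are kept so that acetal and siloxyalkyne survive; TBS and MOM ethers and the chromene are thermally inert at this temperature.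

Step 12
Reactants: 31 6-[(2R)-2-Ar-3-[(tert-butyldimethylsilyl)oxy]propyl]-2-(diethoxymethyl)-5-methoxy-3-[tri(propan-2-yl)silyloxy]phenol
Product: 33 3-[(2R)-2-Ar-3-hydroxypropyl]-2,6-dihydroxy-4-methoxybenzaldehyde, via acetal triol 32 (not isolated)
Conditions: TBAF (3.5 equiv), THF, 0 °C → rt; AcOH–H2O, rt
Reagents that add atoms: water, O
Why: Fluoride cleaves the aryl TIPS and alkyl TBS ethers, and the acetal of a 2,4,6-trioxygenated benzaldehyde hydrolyses at pH 4 through a highly stabilised oxocarbenium ion, conditions under which the aryl MOM ether and the chromene are stable.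

Step 13
Reactants: 33 3-[(2R)-2-Ar-3-hydroxypropyl]-2,6-dihydroxy-4-methoxybenzaldehyde
Product: 34 (3R)-3-Ar-7-hydroxy-5-methoxy-3,4-dihydro-2H-chromene-8-carbaldehyde
Conditions: PPh3, DIAD, THF (0.01 M), 0 °C → rt
Reagents that add atoms: none
Why: Intramolecular Mitsunobu etherification (6-exo-tet): the activated primary alcohol is displaced by the acidic ortho-formyl phenol at C8a, the only hydroxyl that can reach it, and the displacement at CH2 leaves the adjacent stereocentre untouched; high dilution suppresses intermolecular alkylation of the C7 hydroxyl.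

Step 14
Reactants: 34 (3R)-3-Ar-7-hydroxy-5-methoxy-3,4-dihydro-2H-chromene-8-carbaldehyde
Product: 35 (3R)-7-hydroxy-3-(5-hydroxy-2,2-dimethyl-2H-chromen-8-yl)-5-methoxy-3,4-dihydro-2H-chromene-8-carbaldehyde
Conditions: 3 M aq. HCl, MeOH–THF, 45 °C
Reagents that add atoms: none
Why: Acid-catalysed cleavage of the aryl MOM acetal under dilute aqueous conditions, which are commonly applied to 2,2-dimethylchromene-bearing phenols; any acetal formed reversibly at the aldehyde is returned on aqueous work-up.

## Compound list

1 | 4-bromobenzene-1,3-diol (4-bromoresorcinol) | Oc1ccc(Br)c(O)c1 | starting material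
2 | disodium 4-bromobenzene-1,3-diolate | [Na+].[Na+].[O-]c1ccc(Br)c([O-])c1 | intermediate (not isolated)
3 | 2-bromo-5-(methoxymethoxy)phenol | COCOc1ccc(Br)c(O)c1 | intermediate
4 | 3-chloro-3-methylbut-1-yne | CC(C)(Cl)C#C | starting material
5 | 1-bromo-4-(methoxymethoxy)-2-[(2-methylbut-3-yn-2-yl)oxy]benzene | COCOc1ccc(Br)c(OC(C)(C)C#C)c1 | intermediate
6 | 6-bromo-3-(methoxymethoxy)-2-(3-methylbuta-1,2-dien-1-yl)phenol (allenylphenol) | CC(C)=C=Cc1c(O)c(Br)ccc1OCOC | intermediate (not isolated)
7 | 8-bromo-5-(methoxymethoxy)-2,2-dimethyl-2H-chromene | COCOc1ccc(Br)c2c1C=CC(C)(C)O2 | intermediate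
8 | [5-(methoxymethoxy)-2,2-dimethyl-2H-chromen-8-yl]lithium (aryllithium) | [Li]c1ccc(OCOC)c2c1OC(C)(C)C=C2 | intermediate (not isolated)
9 | lithium [5-(methoxymethoxy)-2,2-dimethyl-2H-chromen-8-yl]tri(propan-2-yloxy)borate | [Li+].CC(C)O[B-](OC(C)C)(OC(C)C)c1ccc(OCOC)c2c1OC(C)(C)C=C2 | intermediate (not isolated)
10 | [5-(methoxymethoxy)-2,2-dimethyl-2H-chromen-8-yl]boronic acid | OB(O)c1ccc(OCOC)c2c1OC(C)(C)C=C2 | intermediate
11 | furan-2(5H)-one | O=C1OCC=C1 | starting material
12 | (4R)-4-[5-(methoxymethoxy)-2,2-dimethyl-2H-chromen-8-yl]oxolan-2-one | O=C1C[C@H](c2ccc(OCOC)c3c2OC(C)(C)C=C3)CO1 | intermediate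
13 | lithium (3R)-4-hydroxy-3-[5-(methoxymethoxy)-2,2-dimethyl-2H-chromen-8-yl]butanoate | [Li+].[O-]C(=O)C[C@H](c1ccc(OCOC)c2c1OC(C)(C)C=C2)CO | intermediate (not isolated)
14 | tert-butyldimethylsilyl (3R)-4-[(tert-butyldimethylsilyl)oxy]-3-[5-(methoxymethoxy)-2,2-dimethyl-2H-chromen-8-yl]butanoate | CC(C)(C)[Si](C)(C)OC(=O)C[C@H](c1ccc(OCOC)c2c1OC(C)(C)C=C2)CO[Si](C)(C)C(C)(C)C | intermediate (not isolated)
15 | (3R)-4-[(tert-butyldimethylsilyl)oxy]-3-[5-(methoxymethoxy)-2,2-dimethyl-2H-chromen-8-yl]butanoic acid | OC(=O)C[C@H](c1ccc(OCOC)c2c1OC(C)(C)C=C2)CO[Si](C)(C)C(C)(C)C | intermediate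
16 | mixed anhydride of acid 15 with isobutyl hydrogen carbonate | CC(C)COC(=O)OC(=O)C[C@H](c1ccc(OCOC)c2c1OC(C)(C)C=C2)CO[Si](C)(C)C(C)(C)C | intermediate (not isolated)
17 | (4R)-5-[(tert-butyldimethylsilyl)oxy]-1-diazo-4-[5-(methoxymethoxy)-2,2-dimethyl-2H-chromen-8-yl]pentan-2-one | [N-]=[N+]=CC(=O)C[C@H](c1ccc(OCOC)c2c1OC(C)(C)C=C2)CO[Si](C)(C)C(C)(C)C | intermediate
18 | 2-chloro-1,1-dimethoxyethane (chloroacetaldehyde dimethyl acetal) | ClCC(OC)OC | starting material
19 | sodium methoxyethynide | [Na+].[C-]#COC | intermediate (not isolated)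
20 | methoxyethyne | COC#C | intermediate
21 | (4R)-5-[(tert-butyldimethylsilyl)oxy]-4-[5-(methoxymethoxy)-2,2-dimethyl-2H-chromen-8-yl]pent-1-en-1-one (ketene) | O=C=CC[C@H](c1ccc(OCOC)c2c1OC(C)(C)C=C2)CO[Si](C)(C)C(C)(C)C | intermediate (not isolated)
22 | 4-[(2R)-3-[(tert-butyldimethylsilyl)oxy]-2-[5-(methoxymethoxy)-2,2-dimethyl-2H-chromen-8-yl]propyl]-3-methoxycyclobut-2-en-1-one, both epimers at ring C4 | COC1=CC(=O)C1C[C@H](c1ccc(OCOC)c2c1OC(C)(C)C=C2)CO[Si](C)(C)C(C)(C)C | intermediate
23 | 3,3-diethoxyprop-1-yne | CCOC(OCC)C#C | starting material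
24 | lithium 3,3-diethoxyprop-1-yn-1-ide | [Li+].[C-]#CC(OCC)OCC | intermediate (not isolated)
25 | lithium 3,3-diethoxyprop-1-yn-1-olate | [Li+].[O-]C#CC(OCC)OCC | intermediate (not isolated)
26 | [(3,3-diethoxyprop-1-yn-1-yl)oxy]tri(propan-2-yl)silane | CCOC(OCC)C#CO[Si](C(C)C)(C(C)C)C(C)C | intermediate
27 | (6R)-7-[(tert-butyldimethylsilyl)oxy]-3-methoxy-6-[5-(methoxymethoxy)-2,2-dimethyl-2H-chromen-8-yl]hepta-1,3-dien-1-one (vinylketene) | O=C=CC(OC)=CC[C@H](c1ccc(OCOC)c2c1OC(C)(C)C=C2)CO[Si](C)(C)C(C)(C)C | intermediate (not isolated)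
28 | 4-[(4R)-5-[(tert-butyldimethylsilyl)oxy]-1-methoxy-4-[5-(methoxymethoxy)-2,2-dimethyl-2H-chromen-8-yl]pent-1-en-1-yl]-2-(diethoxymethyl)-3-[tri(propan-2-yl)silyloxy]cyclobut-2-en-1-one (vinylcyclobutenone) | O=C1C(C(OCC)OCC)=C(O[Si](C(C)C)(C(C)C)C(C)C)C1C(OC)=CC[C@H](c1ccc(OCOC)c2c1OC(C)(C)C=C2)CO[Si](C)(C)C(C)(C)C | intermediate (not isolated)
29 | (8R)-9-[(tert-butyldimethylsilyl)oxy]-2-(diethoxymethyl)-5-methoxy-8-[5-(methoxymethoxy)-2,2-dimethyl-2H-chromen-8-yl]-3-[tri(propan-2-yl)silyloxy]nona-1,3,5-trien-1-one (dienylketene) | O=C=C(C(OCC)OCC)C(O[Si](C(C)C)(C(C)C)C(C)C)=CC(OC)=CC[C@H](c1ccc(OCOC)c2c1OC(C)(C)C=C2)CO[Si](C)(C)C(C)(C)C | intermediate (not isolated)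
30 | 6-[(2R)-3-[(tert-butyldimethylsilyl)oxy]-2-[5-(methoxymethoxy)-2,2-dimethyl-2H-chromen-8-yl]propyl]-2-(diethoxymethyl)-5-methoxy-3-[tri(propan-2-yl)silyloxy]cyclohexa-2,4-dien-1-one (cyclohexadienone) | O=C1C(C(OCC)OCC)=C(O[Si](C(C)C)(C(C)C)C(C)C)C=C(OC)C1C[C@H](c1ccc(OCOC)c2c1OC(C)(C)C=C2)CO[Si](C)(C)C(C)(C)C | intermediate (not isolated)
31 | 6-[(2R)-3-[(tert-butyldimethylsilyl)oxy]-2-[5-(methoxymethoxy)-2,2-dimethyl-2H-chromen-8-yl]propyl]-2-(diethoxymethyl)-5-methoxy-3-[tri(propan-2-yl)silyloxy]phenol | CCOC(OCC)c1c(O)c(C[C@H](c2ccc(OCOC)c3c2OC(C)(C)C=C3)CO[Si](C)(C)C(C)(C)C)c(OC)cc1O[Si](C(C)C)(C(C)C)C(C)C | intermediate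
32 | 2-(diethoxymethyl)-4-[(2R)-3-hydroxy-2-[5-(methoxymethoxy)-2,2-dimethyl-2H-chromen-8-yl]propyl]-5-methoxybenzene-1,3-diol (acetal triol) | CCOC(OCC)c1c(O)cc(OC)c(C[C@H](c2ccc(OCOC)c3c2OC(C)(C)C=C3)CO)c1O | intermediate (not isolated)
33 | 2,6-dihydroxy-3-[(2R)-3-hydroxy-2-[5-(methoxymethoxy)-2,2-dimethyl-2H-chromen-8-yl]propyl]-4-methoxybenzaldehyde | O=Cc1c(O)cc(OC)c(C[C@H](c2ccc(OCOC)c3c2OC(C)(C)C=C3)CO)c1O | intermediate
34 | (3R)-7-hydroxy-5-methoxy-3-[5-(methoxymethoxy)-2,2-dimethyl-2H-chromen-8-yl]-3,4-dihydro-2H-chromene-8-carbaldehyde | COc1cc(O)c(C=O)c2c1C[C@H](c1ccc(OCOC)c3c1OC(C)(C)C=C3)CO2 | intermediate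
35 | (3R)-7-hydroxy-3-(5-hydroxy-2,2-dimethyl-2H-chromen-8-yl)-5-methoxy-3,4-dihydro-2H-chromene-8-carbaldehyde | COc1cc(O)c(C=O)c2c1C[C@H](c1ccc(O)c3c1OC(C)(C)C=C3)CO2 | target

## Step count and least certain steps

Total: 14 steps. Longest linear sequence: 12 steps (steps 1–7, 9, 11–14); steps 8 and 10 are side branches.

**Step 11 (key step).** Two processes may fail.
- Slow conversion: the cyclobutenone is a vinylogous ester and may open slowly, and the ynol ether is α-branched and inductively deactivated, so the [2+2] may lag. Ketene self-condensation or acylation of the product phenol could then take over.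
- Loss of ethanol: the ortho-hydroxy acetal may ionise at 110 °C to quinone-methide-type species, which the electron-rich alkyne can intercept.
- Fallback: set out from 22 and replace the acetal by a silyloxymethyl group, which is closer to the alkyl-substituted siloxyalkynes that this annulation is known for. Commercial tert-butyldimethyl(prop-2-yn-1-yloxy)silane is oxidised and silylated as in step 10 to tert-butyldimethyl({3-[tri(propan-2-yl)silyloxy]prop-2-yn-1-yl}oxy)silane F1. Benzannulation of 22 with it should give 6-[(2R)-2-Ar-3-[(tert-butyldimethylsilyl)oxy]propyl]-2-{[(tert-butyldimethylsilyl)oxy]methyl}-5-methoxy-3-[tri(propan-2-yl)silyloxy]phenol F2. Fluoride then frees 4-[(2R)-2-Ar-3-hydroxypropyl]-2-(hydroxymethyl)-5-methoxybenzene-1,3-diol F3, and manganese dioxide oxidises the benzylic alcohol selectively beside the aliphatic one. The route is rejoined at 33.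

**Step 5.** The electron-rich, ortho-alkoxy boronic acid may protodeboronate faster than it transmetalates, and the butenolide is a sluggish acceptor, so turnover may be low.
- Fallback: set out from 10 and set the stereocentre by hydride delivery instead of aryl delivery. Suzuki–Miyaura coupling of 10 with commercial 4-bromofuran-2(5H)-one gives 4-[5-(methoxymethoxy)-2,2-dimethyl-2H-chromen-8-yl]furan-2(5H)-one F4. Copper hydride-catalysed asymmetric conjugate reduction (chiral bisphosphine, polymethylhydrosiloxane) reduces only the activated lactone olefin and returns to 12.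

**Step 9.** The aldoketene may dimerise, the carbene may be diverted before rearrangement, and the chromene or the product cyclobutenone may react photochemically if the light is not selective enough.
- Fallback: set out from 17 and generate the same ketene without light. Silver-catalysed Wolff rearrangement in aqueous THF completes the Arndt–Eistert homologation to (4R)-4-Ar-5-[(tert-butyldimethylsilyl)oxy]pentanoic acid F5. The neutral reagent 1-chloro-N,N,2-trimethylprop-1-en-1-amine converts it to (4R)-4-Ar-5-[(tert-butyldimethylsilyl)oxy]pentanoyl chloride F6. Dehydrochlorination with triethylamine in the presence of 20 gives ketene 21 and, by the same [2+2], returns to 22.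

**Step 1.** Site selectivity between the two phenolic oxygens may be poor, and double alkylation may compete.
- Fallback: set out from 1 and differentiate by size, then exchange the protecting group. The bulky silyl chloride should take the unhindered hydroxyl to give 2-bromo-5-[tri(propan-2-yl)silyloxy]phenol F7. Propargylation as in step 2 gives {4-bromo-3-[(2-methylbut-3-yn-2-yl)oxy]phenoxy}tri(propan-2-yl)silane F8, and rearrangement as in step 3 gives [(8-bromo-2,2-dimethyl-2H-chromen-5-yl)oxy]tri(propan-2-yl)silane F9. Fluoride frees 8-bromo-2,2-dimethyl-2H-chromen-5-ol F10, and MOM protection of this single phenol rejoins the route at 7.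

## Further compounds

F1 | step 11 | tert-butyldimethyl({3-[tri(propan-2-yl)silyloxy]prop-2-yn-1-yl}oxy)silane | CC(C)[Si](C(C)C)(C(C)C)OC#CCO[Si](C)(C)C(C)(C)C
F2 | step 11 | 6-[(2R)-3-[(tert-butyldimethylsilyl)oxy]-2-[5-(methoxymethoxy)-2,2-dimethyl-2H-chromen-8-yl]propyl]-2-{[(tert-butyldimethylsilyl)oxy]methyl}-5-methoxy-3-[tri(propan-2-yl)silyloxy]phenol | CC(C)(C)[Si](C)(C)OCc1c(O)c(C[C@H](c2ccc(OCOC)c3c2OC(C)(C)C=C3)CO[Si](C)(C)C(C)(C)C)c(OC)cc1O[Si](C(C)C)(C(C)C)C(C)C
F3 | step 11 | 4-[(2R)-3-hydroxy-2-[5-(methoxymethoxy)-2,2-dimethyl-2H-chromen-8-yl]propyl]-2-(hydroxymethyl)-5-methoxybenzene-1,3-diol | OCc1c(O)cc(OC)c(C[C@H](c2ccc(OCOC)c3c2OC(C)(C)C=C3)CO)c1O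
F4 | step 5 | 4-[5-(methoxymethoxy)-2,2-dimethyl-2H-chromen-8-yl]furan-2(5H)-one | O=C1OCC(c2ccc(OCOC)c3c2OC(C)(C)C=C3)=C1
F5 | step 9 | (4R)-5-[(tert-butyldimethylsilyl)oxy]-4-[5-(methoxymethoxy)-2,2-dimethyl-2H-chromen-8-yl]pentanoic acid | OC(=O)CC[C@H](c1ccc(OCOC)c2c1OC(C)(C)C=C2)CO[Si](C)(C)C(C)(C)C
F6 | step 9 | (4R)-5-[(tert-butyldimethylsilyl)oxy]-4-[5-(methoxymethoxy)-2,2-dimethyl-2H-chromen-8-yl]pentanoyl chloride | ClC(=O)CC[C@H](c1ccc(OCOC)c2c1OC(C)(C)C=C2)CO[Si](C)(C)C(C)(C)C
F7 | step 1 | 2-bromo-5-[tri(propan-2-yl)silyloxy]phenol | CC(C)[Si](C(C)C)(C(C)C)Oc1ccc(Br)c(O)c1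
F8 | step 1 | {4-bromo-3-[(2-methylbut-3-yn-2-yl)oxy]phenoxy}tri(propan-2-yl)silane | CC(C)[Si](C(C)C)(C(C)C)Oc1ccc(Br)c(OC(C)(C)C#C)c1
F9 | step 1 | [(8-bromo-2,2-dimethyl-2H-chromen-5-yl)oxy]tri(propan-2-yl)silane | CC(C)[Si](C(C)C)(C(C)C)Oc1ccc(Br)c2c1C=CC(C)(C)O2
F10 | step 1 | 8-bromo-2,2-dimethyl-2H-chromen-5-ol | Oc1ccc(Br)c2c1C=CC(C)(C)O2
A1 | alternative 1 | (3R)-3-{5-[(tert-butyldimethylsilyl)oxy]-2,2-dimethyl-2H-chromen-8-yl}-5,7-dimethoxy-3,4-dihydro-2H-chromen-2-ol (anomeric mixture) | COc1cc(OC)cc2c1C[C@H](c1ccc(O[Si](C)(C)C(C)(C)C)c3c1OC(C)(C)C=C3)C(O)O2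
A2 | alternative 1 | 3,5-dimethoxy-2-[(phenylsulfonyl)methyl]phenol | COc1cc(O)c(CS(=O)(=O)c2ccccc2)c(OC)c1
A3 | alternative 1 | 2-{5-[(tert-butyldimethylsilyl)oxy]-2,2-dimethyl-2H-chromen-8-yl}acetaldehyde | O=CCc1ccc(O[Si](C)(C)C(C)(C)C)c2c1OC(C)(C)C=C2
A4 | alternative 2 | 3-{4-[(2,2-dimethylpropanoyl)oxy]-2-[tri(propan-2-yl)silyloxy]phenyl}-5,7-dimethoxy-1-benzopyrylium chloride | COc1cc(OC)c2cc(-c3ccc(OC(=O)C(C)(C)C)cc3O[Si](C(C)C)(C(C)C)C(C)C)c[o+]c2c1.[Cl-]
A5 | alternative 2 | 4,6-dimethoxy-1-benzofuran | COc1cc(OC)c2ccoc2c1
A6 | alternative 2 | 4-(3-chloro-3H-diazirin-3-yl)-3-[tri(propan-2-yl)silyloxy]phenyl 2,2-dimethylpropanoate | ClC1(N=N1)c1ccc(OC(=O)C(C)(C)C)cc1O[Si](C(C)C)(C(C)C)C(C)C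
A7 | alternative 3 | (3R)-3-{2,2-dimethyl-5-[tri(propan-2-yl)silyloxy]-2H-chromen-8-yl}-7-hydroxy-5-methoxy-3,4-dihydro-2H-chromene-8-carbaldehyde | COc1cc(O)c(C=O)c2c1C[C@H](c1ccc(O[Si](C(C)C)(C(C)C)C(C)C)c3c1OC(C)(C)C=C3)CO2
A8 | alternative 3 | (3R)-7-hydroxy-5-methoxy-3-{2-[(2-methylbut-3-yn-2-yl)oxy]-4-[tri(propan-2-yl)silyloxy]phenyl}-3,4-dihydro-2H-chromene-8-carbaldehyde | COc1cc(O)c(C=O)c2c1C[C@H](c1ccc(O[Si](C(C)C)(C(C)C)C(C)C)cc1OC(C)(C)C#C)CO2
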